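**Retrosynthetic overview**
- All six rings (A, B and C of each flavone unit) are bought ready-made in apigenin 1, so no ring is formed in the route.
- Both halves come from one monomer, genkwanin 2, which is 1 methylated at O7.
- Aryl donor half: 2 ⇒ 4'-O-MOM ether 3 ⇒ 6-iodide 4, with the iodine placed ortho to the free 5-OH.
- Key disconnection, made last: the diaryl ether bond C6''–O4'. Thus 4 + 2 ⇒ MOM-protected dimer 5 ⇒ target 6.

Assumption: the target has no stereocentre and no hindered axis (the diaryl ether turns freely), so it is achiral, the given SMILES defines it fully, and there is no enantiomer to select.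

**Step 1**
Reactants: 1 apigenin
Product: 2 genkwanin (apigenin 7-methyl ether)
Conditions: Me2SO4 (1.05 equiv), K2CO3 (1.0 equiv), DMF, rt, 12 h
Reagents that add atoms: dimethyl sulfate, COS(=O)(=O)OC
Why: Williamson ether synthesis under acidity control: the 7-OH (para to the C4 carbonyl) is the most acidic, the 4'-OH is about one pKa unit weaker and the 5-OH is locked in a hydrogen bond to C4=O, so one equivalent each of base and methylating agent goes to O7 first; no stereocentre is formed.

**Step 2**
Reactants: 2 genkwanin (the part not kept for step 4)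
Product: 3 4'-O-MOM-genkwanin
Conditions: MOMCl (1.2 equiv), K2CO3 (1.5 equiv), DMF, 0 °C to rt, 3 h
Reagents that add atoms: chloromethyl methyl ether, COCCl
Why: Williamson-type O-alkylation (acetal protection): only the 4'-OH ionises freely while the chelated 5-OH stays untouched, and the MOM group later stops the iodide from condensing with itself and tempers ring B against iodination.

**Step 3**
Reactants: 3 4'-O-MOM-genkwanin
Product: 4 6-iodo-4'-O-MOM-genkwanin
Conditions: BnMe3N·ICl2 (1.1 equiv), CaCO3 (1.5 equiv), CH2Cl2–MeOH 5:2, rt, 16 h, dark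
Reagents that add atoms: benzyltrimethylammonium dichloroiodate, C[N+](C)(C)Cc1ccccc1.Cl[I-]Cl
Why: Electrophilic aromatic iodination steered by the free 5-OH: with O7 alkylated and O5 free, the iodine goes ortho to the phenol (C6) and not to C8, as is known for the 4'-O-methyl analogue, and CaCO3 takes up the HCl so the acetal survives.

**Step 4**
Reactants: 4 6-iodo-4'-O-MOM-genkwanin (1.0 equiv); 2 genkwanin (1.5 equiv)
Product: 6 target, via MOM-protected biflavone 5 (not isolated)
Conditions: CuI (20 mol %), Cs2CO3 (4.5 equiv), 4 Å MS, NMP, 105 °C, Ar, 24 h; then excess HCl (3 mol/L in MeOH), 55 °C, 3 h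
Reagents that add atoms: none
Why: Proposed new method: ortho-phenoxide-directed Ullmann aryloxylation without ancillary ligand: the 5-OH of 4 is left free on purpose, and as its caesium phenoxide it binds monovalent copper that already carries the 4'-phenoxide of 2, while the neighbouring iodine closes a five-membered oxygen–copper–iodine chelate, so oxidative addition into the hindered, electron-rich C6–iodine bond becomes intramolecular instead of the slow bimolecular step of an ordinary Ullmann coupling; the trivalent aryl copper so formed can pair C6 only with the 4'-aryloxide (pairing with O5 would need a three-membered ring), and carbon–oxygen reductive elimination from trivalent copper is fastest for weakly basic oxygen partners such as this vinylogous-acid phenoxide; the MOM acetal is then methanolysed by HCl in the same flask; closest known reaction types are the ligand-free CuBr/NaOMe methanolysis of ortho-halophenols (5-iodovanillin, 6- and 8-bromo-5-hydroxyflavones) and the Ullmann diaryl ether synthesis, neither shown with a phenoxide nucleophile at C6 of an unprotected 5-hydroxyflavone; no stereocentre is formed.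

**Compound list**

1 | apigenin, 5,7-dihydroxy-2-(4-hydroxyphenyl)-4H-chromen-4-one (achiral) | O=c1cc(-c2ccc(O)cc2)oc2cc(O)cc(O)c12 | starting material
2 | genkwanin, 5-hydroxy-2-(4-hydroxyphenyl)-7-methoxy-4H-chromen-4-one (achiral) | COc1cc(O)c2c(=O)cc(-c3ccc(O)cc3)oc2c1 | intermediate
3 | 4'-O-MOM-genkwanin, 5-hydroxy-7-methoxy-2-[4-(methoxymethoxy)phenyl]-4H-chromen-4-one (achiral) | COc1cc(O)c2c(=O)cc(-c3ccc(OCOC)cc3)oc2c1 | intermediate
4 | 6-iodo-4'-O-MOM-genkwanin, 5-hydroxy-6-iodo-7-methoxy-2-[4-(methoxymethoxy)phenyl]-4H-chromen-4-one (achiral) | COc1cc2oc(-c3ccc(OCOC)cc3)cc(=O)c2c(O)c1I | intermediate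
5 | MOM-protected biflavone (achiral) | COc1cc(O)c2c(=O)cc(-c3ccc(Oc4c(OC)cc5oc(-c6ccc(OCOC)cc6)cc(=O)c5c4O)cc3)oc2c1 | intermediate
6 | 5-hydroxy-6-[4-(5-hydroxy-7-methoxy-4-oxo-4H-chromen-2-yl)phenoxy]-2-(4-hydroxyphenyl)-7-methoxy-4H-chromen-4-one (achiral) | COc1cc(O)c2c(=O)cc(-c3ccc(Oc4c(OC)cc5oc(-c6ccc(O)cc6)cc(=O)c5c4O)cc3)oc2c1 | target

**Total step count:** 4
**Longest linear sequence:** 4 (1 → 2 → 3 → 4 → 6). Compound 2 enters twice, as precursor of 4 and as the phenol in step 4.

**Three steps most likely to fail**

**Step 4 (the new step).**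
- Risks: the iodide is doubly ortho-oxygenated and electron-rich, and the phenoxide is a weak nucleophile.
- Copper may also rest in the 5-olate/4-keto pockets, and hydrodeiodination would return 3.
- The fallback uses known chemistry with reversed polarity. It sets out from 4 and comes back at 6.
- Copper-catalysed hydroxylation of 4 (Cu(acac)2, N,N'-bis(4-hydroxy-2,6-dimethylphenyl)oxalamide, LiOH, DMSO–H2O, 80 °C) gives 5,6-dihydroxy-7-methoxy-4'-(methoxymethoxy)flavone F1.
- Separately, purchased 2'-hydroxy-4',6'-dimethoxyacetophenone and 4-fluorobenzaldehyde condense (KOH, EtOH, rt) to (E)-3-(4-fluorophenyl)-1-(2-hydroxy-4,6-dimethoxyphenyl)prop-2-en-1-one F2.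
- I2 (cat.), DMSO, 130 °C then closes this chalcone to 4'-fluoro-5,7-dimethoxyflavone F3.
- K2CO3, DMF, 120 °C under argon joins the unchelated, electron-rich 6-OH of F1 to the carbonyl-activated C4' of F3 by SNAr. This is the electronically matched pairing, and it gives the 5-O-methyl-4'''-O-MOM derivative of the target, F4.
- BCl3, CH2Cl2, −20 to 0 °C, then MeOH, removes only the peri 5-O-methyl group and the MOM group and delivers 6.

**Step 1.**
- Risk: the acidity gap between 7-OH and 4'-OH is small, so 7,4'-dimethylation and unreacted 1 lower the yield.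
- The fallback replaces acidity control by protecting-group control. It sets out from 1 and comes back at 2.
- Ac2O, pyridine gives apigenin 5,7,4'-triacetate F5.
- PhSH, imidazole, NMP, rt cleaves only the 7-acetate, the ester of the best leaving phenoxide, and gives apigenin 5,4'-diacetate F6.
- Me2SO4, K2CO3, acetone gives genkwanin 5,4'-diacetate F7.
- K2CO3, MeOH, rt gives 2.

**Step 3.**
- Risks: some C8 or 6,8-di-iodination, which would end in the wrong ether isomer.
- The site must be checked by HMBC from the chelated 5-OH proton to the iodine-bearing carbon.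
- The fallback gives up the C6 halide and lets the reaction geometry fix the site. It sets out from 3 and comes back at 6.
- Compound 3 has one free phenol and one free position ortho to it, so ortho-oxygen transfer from pentavalent iodine (IBX, DMF, rt) can only end at C6. This gives the ortho-quinone 7-methoxy-2-[4-(methoxymethoxy)phenyl]chromene-4,5,6-trione F8.
- Aqueous Na2S2O4 reduces the quinone in the same pot to the catechol F1.
- From there the SNAr with the fluoroflavone F3 to the protected biflavone F4, and the BCl3 cleavage described above, lead to 6.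

**Further compounds**
F1 | step 4 | 5,6-dihydroxy-7-methoxy-2-[4-(methoxymethoxy)phenyl]-4H-chromen-4-one | COc1cc2oc(-c3ccc(OCOC)cc3)cc(=O)c2c(O)c1O
F2 | step 4 | (E)-3-(4-fluorophenyl)-1-(2-hydroxy-4,6-dimethoxyphenyl)prop-2-en-1-one | COc1cc(O)c(C(=O)/C=C/c2ccc(F)cc2)c(OC)c1
F3 | step 4 | 4'-fluoro-5,7-dimethoxyflavone | COc1cc(OC)c2c(=O)cc(-c3ccc(F)cc3)oc2c1
F4 | step 4 | 5-O-methyl-4'''-O-MOM derivative of the target | COc1cc(OC)c2c(=O)cc(-c3ccc(Oc4c(OC)cc5oc(-c6ccc(OCOC)cc6)cc(=O)c5c4O)cc3)oc2c1
F5 | step 1 | apigenin 5,7,4'-triacetate | CC(=O)Oc1ccc(cc1)-c1cc(=O)c2c(OC(C)=O)cc(OC(C)=O)cc2o1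
F6 | step 1 | apigenin 5,4'-diacetate | CC(=O)Oc1ccc(cc1)-c1cc(=O)c2c(OC(C)=O)cc(O)cc2o1
F7 | step 1 | genkwanin 5,4'-diacetate | CC(=O)Oc1ccc(cc1)-c1cc(=O)c2c(OC(C)=O)cc(OC)cc2o1
F8 | step 3 | 7-methoxy-2-[4-(methoxymethoxy)phenyl]chromene-4,5,6-trione | COC1=CC2=C(C(=O)C=C(O2)c2ccc(OCOC)cc2)C(=O)C1=O
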